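**Retrosynthetic overview**
- The target is a C2-symmetric 2,2'-biquinone. It is traced back, through cleavage of two isopropyl vinylogous esters and a hydroquinone-to-quinone oxidation, to a 2,2'-bi(hydroquinone).
- Key disconnection: both six-membered rings come at once from two four-membered rings. A buta-1,3-diene carrying a 4-hydroxycyclobutenone on each terminus undergoes a twofold thermal 4π-opening/6π-closure ring expansion (four to six atoms, twice).
- Enabling feature: in each quinone ring the contiguous carbons C(=O)–C(CH3)=C(OH)–C(=O) (C-3 to C-6) are a squarate-type four-carbon unit. The other two ring carbons (biaryl carbon C-1 and phenethyl-bearing C-2) join with C-1'/C-2' of the twin ring into a 1,4-dialkylbuta-1,3-diene, C-2=C-1–C-1'=C-2'. Its central σ-bond is the biaryl bond, so no hindered aryl–aryl coupling is needed.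
- The bis(cyclobutenone) comes from a (3Z,5Z)-3,6-dilithio-octa-3,5-diene and two molecules of 3-isopropoxy-4-methylcyclobutenedione (diisopropyl squarate + MeLi). The diene comes from a Glaser diyne by twofold syn-protoboration and iododeboronation; the diyne from 2-methoxybenzyl chloride and silylpropyne.
- Order of ring formation: the anisole rings and the four-membered rings are bought; quinone rings A and B are formed together, last, in the key step.

Key step: step 7

Assumption: the target SMILES carries no stereodescriptor, so the hindered biaryl axis is taken as unspecified (racemic). The only stereochemical elements to control are the two alkene geometries of the diene precursor.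

**Step 1**
Reactants: 1 trimethyl(prop-1-yn-1-yl)silane; 2 1-(chloromethyl)-2-methoxybenzene
Product: 5 1-(but-3-yn-1-yl)-2-methoxybenzene, via propargyllithium 3 (not isolated), via silylated alkyne 4 (not isolated)
Conditions: n-BuLi, THF, −78 to −20 °C; 2, −78 °C to rt; then K2CO3, MeOH, rt
Reagents that add atoms: none
Why: Propargylic lithiation of the silyl-capped propyne and SN2 alkylation by the benzylic chloride should give the acetylenic rather than the allenic product because silicon blocks the alkyne terminus, and K2CO3/MeOH protodesilylation then frees the terminal alkyne.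

**Step 2**
Reactants: 5 1-(but-3-yn-1-yl)-2-methoxybenzene (two molecules)
Product: 6 1,8-bis(2-methoxyphenyl)octa-3,5-diyne
Conditions: CuCl (cat.), TMEDA, O2 (1 atm), acetone, rt
Reagents that add atoms: none
Why: Glaser–Hay oxidative homocoupling of a terminal alkyl alkyne is general, and the aryl methyl ethers are inert to it.

**Step 3**
Reactants: 6 1,8-bis(2-methoxyphenyl)octa-3,5-diyne
Product: 8 2,2'-[(3Z,5Z)-1,8-bis(2-methoxyphenyl)octa-3,5-diene-3,6-diyl]bis(4,4,5,5-tetramethyl-1,3,2-dioxaborolane), via monoborylated enyne 7 (not isolated)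
Conditions: B2pin2 (2.4 equiv), CuCl (10 mol %), P(p-tolyl)3 (12 mol %), NaOt-Bu (20 mol %), MeOH (4 equiv), THF, rt
Reagents that add atoms: bis(pinacolato)diboron, CC1(C)OB(OC1(C)C)B1OC(C)(C)C(C)(C)O1
Why: Copper-catalysed protoboration (syn-borylcupration, then protonation of the C–Cu bond by MeOH with retention) should place boron on the outer carbon of the conjugated diyne, because copper prefers the carbon conjugated to the remaining unsaturation, and the same bias should operate on enyne 7, so each new C–B bond ends up cis to the new C–H bond.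

**Step 4**
Reactants: 8 the (3Z,5Z)-bis(pinacolboronate)
Product: 9 (3E,5E)-3,6-diiodo-1,8-bis(2-methoxyphenyl)octa-3,5-diene
Conditions: I2, aq. NaOH (3 M), THF, 0 °C, dark
Reagents that add atoms: iodine, [I][I]
Why: Iododeboronation of the hydroxide ate complex of an alkenyl pinacolboronate proceeds with retention of alkene geometry, so each iodine should stay cis to the vinylic hydrogen.

**Step 5**
Reactants: 10 3,4-di(propan-2-yloxy)cyclobut-3-ene-1,2-dione (diisopropyl squarate)
Product: 13 3-methyl-4-(propan-2-yloxy)cyclobut-3-ene-1,2-dione, via lithium alkoxide 11 (not isolated), via trifluoroacetate 12 (not isolated)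
Conditions: MeLi, THF, −78 °C; then (CF3CO)2O, −78 °C to rt; H2O
Reagents that add atoms: methyllithium, [Li]C; water, O
Why: 1,2-Addition of MeLi to one carbonyl of the symmetrical squarate, then trifluoroacetylation, ionisation of the allylic ester and hydrolytic loss of one isopropoxy group, is the standard entry to 3-alkoxy-4-alkylcyclobutenediones.

**Step 6**
Reactants: 9 the (3E,5E)-diiodide; 13 3-methyl-4-(propan-2-yloxy)cyclobut-3-ene-1,2-dione (two molecules)
Product: 15 4,4'-[(3E,5E)-1,8-bis(2-methoxyphenyl)octa-3,5-diene-3,6-diyl]bis[4-hydroxy-2-methyl-3-(propan-2-yloxy)cyclobut-2-en-1-one] (mixture of diastereomers at the two carbinol carbons), via dilithiodiene 14 (not isolated)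
Conditions: t-BuLi (4.2 equiv), Et2O, −78 °C; then 13 (2.2 equiv), THF, −78 °C; H2O
Reagents that add atoms: none
Why: Iodine–lithium exchange is stereoretentive and alkenyllithiums add to the ketone-like carbonyl of 13 (the one next to the alkoxy-bearing carbon) rather than to the vinylogous ester carbonyl, while the two carbinol centres form without control, which is irrelevant because step 7 destroys both.

**Step 7**
Reactants: 15 the diene-bridged bis(4-hydroxycyclobutenone)
Product: 21 2,2'-bis[2-(2-methoxyphenyl)ethyl]-5,5'-dimethyl-4,4'-di(propan-2-yloxy)-[1,1'-biphenyl]-3,3',6,6'-tetrol, via dienylketene 16 (not isolated), via cyclohexadienone 17 (not isolated), via half-expanded hydroquinone 18 (not isolated), via second dienylketene 19 (not isolated), via second cyclohexadienone 20 (not isolated)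
Conditions: p-xylene (0.01 M), 138 °C, Ar
Reagents that add atoms: none
Why: Each 4-alkenyl-4-hydroxycyclobutenone should undergo thermal conrotatory 4π ring opening to a dienylketene, which closes between the ketene carbon and the diene CH and enolises, so each four-membered ring is expanded by two alkene carbons into a benzene-1,4-diol ring and the central σ-bond of the diene becomes the biaryl bond. The closest known reaction type is the thermal ring expansion of 4-alkenyl- and 4-aryl-4-hydroxycyclobutenones to hydroquinones (Moore-type rearrangement), here run twice in one molecule. Each six-membered ring is closed by a disrotatory 6π-electrocyclisation. No stereocentre survives, since the sp3 carbons of 17 and 20 are erased on enolisation and both carbinol centres of 15 become aromatic carbons. The step needs inward rotation of the alkenyl group on ring opening, which the outward preference of the hydroxyl group secures; it needs 6π closure at an unhindered CH terminus without 8π closure onto the far alkene, which the E geometry from steps 3 and 4 (ring carbon cis to H) secures; and it needs the O/CH3/O-iPr/O pattern around each ring, which the regiochemistry of step 6 fixes.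

**Step 8**
Reactants: 21 the biphenyl-3,3',6,6'-tetrol
Product: 22 2,2'-bis[2-(2-methoxyphenyl)ethyl]-5,5'-dimethyl-4,4'-di(propan-2-yloxy)-[1,1'-bi(cyclohexa-1,4-dien-1-yl)]-3,3',6,6'-tetrone
Conditions: Ag2O, MgSO4, Et2O, rt
Reagents that add atoms: none
Why: Ag2O dehydrogenates para-hydroquinones to quinones under neutral conditions that leave the anisole and isopropyl ethers untouched.

**Step 9**
Reactants: 22 the bis(isopropoxy)biquinone
Product: 23 4,4'-dihydroxy-2,2'-bis[2-(2-methoxyphenyl)ethyl]-5,5'-dimethyl-[1,1'-bi(cyclohexa-1,4-dien-1-yl)]-3,3',6,6'-tetrone (CNP0293637.0)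
Conditions: NaOH (1 M aq.), THF/MeOH, 0 °C to rt; then HCl (1 M)
Reagents that add atoms: sodium hydroxide, [Na+].[OH-]
Why: Hydroxide should add to the alkoxy-bearing carbon of each 2-alkoxy-1,4-quinone (a vinylogous ester) and expel isopropoxide by addition–elimination, the vinylogous carboxylate resisting further attack until acidification, while the aryl methyl ethers are inert.

**Compound list**
1 | trimethyl(prop-1-yn-1-yl)silane | CC#C[Si](C)(C)C | starting material
2 | 1-(chloromethyl)-2-methoxybenzene | COc1ccccc1CCl | starting material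
3 | [3-(trimethylsilyl)prop-2-yn-1-yl]lithium | [Li]CC#C[Si](C)(C)C | intermediate
4 | [4-(2-methoxyphenyl)but-1-yn-1-yl]trimethylsilane | COc1ccccc1CCC#C[Si](C)(C)C | intermediate
5 | 1-(but-3-yn-1-yl)-2-methoxybenzene | COc1ccccc1CCC#C | intermediate
6 | 1,8-bis(2-methoxyphenyl)octa-3,5-diyne | COc1ccccc1CCC#CC#CCCc1ccccc1OC | intermediate
7 | 2-[(3Z)-1,8-bis(2-methoxyphenyl)oct-3-en-5-yn-3-yl]-4,4,5,5-tetramethyl-1,3,2-dioxaborolane | COc1ccccc1CC/C(B2OC(C)(C)C(C)(C)O2)=C\C#CCCc1ccccc1OC | intermediate
8 | 2,2'-[(3Z,5Z)-1,8-bis(2-methoxyphenyl)octa-3,5-diene-3,6-diyl]bis(4,4,5,5-tetramethyl-1,3,2-dioxaborolane) | COc1ccccc1CC/C(B2OC(C)(C)C(C)(C)O2)=C\C=C(/CCc1ccccc1OC)B1OC(C)(C)C(C)(C)O1 | intermediate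
9 | (3E,5E)-3,6-diiodo-1,8-bis(2-methoxyphenyl)octa-3,5-diene | I/C(CCc1ccccc1OC)=C/C=C(\CCc1ccccc1OC)I | intermediate
10 | 3,4-di(propan-2-yloxy)cyclobut-3-ene-1,2-dione | CC(C)OC1=C(OC(C)C)C(=O)C1=O | starting material
11 | lithium 1-methyl-4-oxo-2,3-di(propan-2-yloxy)cyclobut-2-en-1-olate (racemic) | [Li]OC1(C)C(=O)C(OC(C)C)=C1OC(C)C | intermediate
12 | 1-methyl-4-oxo-2,3-di(propan-2-yloxy)cyclobut-2-en-1-yl trifluoroacetate (racemic) | CC1(OC(=O)C(F)(F)F)C(=O)C(OC(C)C)=C1OC(C)C | intermediate
13 | 3-methyl-4-(propan-2-yloxy)cyclobut-3-ene-1,2-dione | CC1=C(OC(C)C)C(=O)C1=O | intermediate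
14 | [(3Z,5Z)-1,8-bis(2-methoxyphenyl)octa-3,5-diene-3,6-diyl]dilithium (each Li cis to the vinylic H) | COc1ccccc1CC/C([Li])=C\C=C(/CCc1ccccc1OC)[Li] | intermediate
15 | 4,4'-[(3E,5E)-1,8-bis(2-methoxyphenyl)octa-3,5-diene-3,6-diyl]bis[4-hydroxy-2-methyl-3-(propan-2-yloxy)cyclobut-2-en-1-one] (carbinol centres unassigned, mixture of diastereomers) | COc1ccccc1CC/C(C2(O)C(=O)C(C)=C2OC(C)C)=C\C=C(/CCc1ccccc1OC)C1(O)C(=O)C(C)=C1OC(C)C | intermediate
16 | dienylketene from opening of one cyclobutenone of 15 (ketene cis to the alkenyl group, diene E,E) | O=C=C(C)/C(OC(C)C)=C(O)\C(CCc1ccccc1OC)=C\C=C(/CCc1ccccc1OC)C1(O)C(=O)C(C)=C1OC(C)C | intermediate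
17 | cyclohexa-2,4-dienone from 6π closure of 16 (sp3 ring carbon and carbinol centre unassigned) | O=C1C(C)=C(OC(C)C)C(O)=C(CCc2ccccc2OC)C1/C=C(\CCc1ccccc1OC)C1(O)C(=O)C(C)=C1OC(C)C | intermediate
18 | half-expanded compound: hydroquinone ring carrying the (E)-alkenyl 4-hydroxycyclobutenone | COc1ccccc1CCc1c(O)c(OC(C)C)c(C)c(O)c1/C=C(\CCc1ccccc1OC)C1(O)C(=O)C(C)=C1OC(C)C | intermediate
19 | dienylketene from opening of the second cyclobutenone of 18 | COc1ccccc1CCc1c(O)c(OC(C)C)c(C)c(O)c1/C=C(CCc1ccccc1OC)/C(O)=C(OC(C)C)\C(C)=C=O | intermediate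
20 | cyclohexa-2,4-dienone from 6π closure of 19 (sp3 ring carbon unassigned) | COc1ccccc1CCc1c(O)c(OC(C)C)c(C)c(O)c1C1C(=O)C(C)=C(OC(C)C)C(O)=C1CCc1ccccc1OC | intermediate
21 | 2,2'-bis[2-(2-methoxyphenyl)ethyl]-5,5'-dimethyl-4,4'-di(propan-2-yloxy)-[1,1'-biphenyl]-3,3',6,6'-tetrol | COc1ccccc1CCc1c(O)c(OC(C)C)c(C)c(O)c1-c1c(O)c(C)c(OC(C)C)c(O)c1CCc1ccccc1OC | intermediate
22 | 2,2'-bis[2-(2-methoxyphenyl)ethyl]-5,5'-dimethyl-4,4'-di(propan-2-yloxy)-[1,1'-bi(cyclohexa-1,4-dien-1-yl)]-3,3',6,6'-tetrone | COc1ccccc1CCC1=C(C2=C(CCc3ccccc3OC)C(=O)C(OC(C)C)=C(C)C2=O)C(=O)C(C)=C(OC(C)C)C1=O | intermediate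
23 | 4,4'-dihydroxy-2,2'-bis[2-(2-methoxyphenyl)ethyl]-5,5'-dimethyl-[1,1'-bi(cyclohexa-1,4-dien-1-yl)]-3,3',6,6'-tetrone | COc1ccccc1CCC1=C(C2=C(CCc3ccccc3OC)C(=O)C(O)=C(C)C2=O)C(=O)C(C)=C(O)C1=O | target

**Count**
Total steps: 9. Longest linear sequence: 8 (steps 1, 2, 3, 4, 6, 7, 8, 9); step 5 is a one-step side branch.

**Steps most likely to fail**

1. Step 3. The second borylcupration may lose regiocontrol (boron delivered to an inner carbon), or the propargyl-type copper intermediate may be protonated at the remote carbon (cumulene formation), so the diene would form as a mixture.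
   Fallback: it gives up the substituted diene, sets out from dione 13 and comes back at biquinone 22. Tin–lithium exchange of commercial (E)-1,2-bis(tributylstannyl)ethene (n-BuLi, THF, −78 °C) should give (E)-2-(tributylstannyl)ethenyllithium F1. Its addition to 13 should give 4-hydroxy-2-methyl-3-(propan-2-yloxy)-4-[(E)-2-(tributylstannyl)ethenyl]cyclobut-2-en-1-one F2. CuCl-mediated oxidative homocoupling of the alkenylstannane (DMF, rt, retention of geometry) should give 4,4'-[(1E,3E)-buta-1,3-diene-1,4-diyl]bis[4-hydroxy-2-methyl-3-(propan-2-yloxy)cyclobut-2-en-1-one] F3. The same twofold thermal ring expansion (p-xylene, 138 °C) should give 5,5'-dimethyl-4,4'-di(propan-2-yloxy)-[1,1'-biphenyl]-3,3',6,6'-tetrol F4, and Ag2O should give 5,5'-dimethyl-4,4'-di(propan-2-yloxy)-[1,1'-bi(cyclohexa-1,4-dien-1-yl)]-3,3',6,6'-tetrone F5. The only unsubstituted carbon of each quinone ring is then alkylated by the 2-(2-methoxyphenyl)ethyl radical from 3-(2-methoxyphenyl)propanoic acid (AgNO3 cat., (NH4)2S2O8, MeCN/H2O, 65 °C; Minisci-type decarboxylative alkylation) to reach 22.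

2. Step 7. Biaryl congestion may retard the second electrocyclisation, so that the second ketene is intercepted by a phenolic hydroxyl of the first-formed ring or oligomerises.
   Fallback: it builds the two rings separately and joins them afterwards; it sets out from 2 and 13 and comes back at 21. Chloride 2 is converted (Mg, THF) into (2-methoxybenzyl)magnesium chloride F6, which with 2,3-dibromoprop-1-ene should give 1-(3-bromobut-3-en-1-yl)-2-methoxybenzene F7. Bromine–lithium exchange (t-BuLi, −78 °C) should give [4-(2-methoxyphenyl)but-1-en-2-yl]lithium F8. Its addition to 13 should give 4-hydroxy-4-[4-(2-methoxyphenyl)but-1-en-2-yl]-2-methyl-3-(propan-2-yloxy)cyclobut-2-en-1-one F9. A single ring expansion (toluene, 110 °C) should give 5-[2-(2-methoxyphenyl)ethyl]-2-methyl-3-(propan-2-yloxy)benzene-1,4-diol F10, half of which is oxidised (Ag2O) to 5-[2-(2-methoxyphenyl)ethyl]-2-methyl-3-(propan-2-yloxy)cyclohexa-2,5-diene-1,4-dione F11. BF3·OEt2-promoted addition of the only free aromatic CH of F10 to the only unsubstituted quinone carbon of F11 (quinone–hydroquinone coupling of Friedel–Crafts type) and tautomerisation should give 21.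

3. Step 9. Base-mediated degradation of the biquinone (redox disproportionation or intramolecular O-cyclisation) may compete with cleavage of the hindered vinylogous esters.
   Fallback: it removes the isopropyl groups before oxidation under Lewis-acid conditions; it sets out from 21 and comes back at 23. BCl3 (CH2Cl2, −78 to 0 °C) cleaves aryl isopropyl ethers in preference to aryl methyl ethers and should give 2,2'-bis[2-(2-methoxyphenyl)ethyl]-5,5'-dimethyl-[1,1'-biphenyl]-3,3',4,4',6,6'-hexol F12. Air or Ag2O should then oxidise each 1,2,4-trihydroxyarene ring to the 2-hydroxy-1,4-quinone, giving 23.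

**Further compounds**
F1 | step 3 | (E)-2-(tributylstannyl)ethenyllithium | CCCC[Sn](CCCC)(CCCC)/C=C/[Li]
F2 | step 3 | 4-hydroxy-2-methyl-3-(propan-2-yloxy)-4-[(E)-2-(tributylstannyl)ethenyl]cyclobut-2-en-1-one (racemic) | CCCC[Sn](CCCC)(CCCC)/C=C/C1(O)C(=O)C(C)=C1OC(C)C
F3 | step 3 | 4,4'-[(1E,3E)-buta-1,3-diene-1,4-diyl]bis[4-hydroxy-2-methyl-3-(propan-2-yloxy)cyclobut-2-en-1-one] (mixture of diastereomers) | CC(C)OC1=C(C)C(=O)C1(O)/C=C/C=C/C1(O)C(=O)C(C)=C1OC(C)C
F4 | step 3 | 5,5'-dimethyl-4,4'-di(propan-2-yloxy)-[1,1'-biphenyl]-3,3',6,6'-tetrol | CC(C)Oc1c(C)c(O)c(-c2cc(O)c(OC(C)C)c(C)c2O)cc1O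
F5 | step 3 | 5,5'-dimethyl-4,4'-di(propan-2-yloxy)-[1,1'-bi(cyclohexa-1,4-dien-1-yl)]-3,3',6,6'-tetrone | CC(C)OC1=C(C)C(=O)C(C2=CC(=O)C(OC(C)C)=C(C)C2=O)=CC1=O
F6 | step 7 | (2-methoxybenzyl)magnesium chloride | COc1ccccc1C[Mg]Cl
F7 | step 7 | 1-(3-bromobut-3-en-1-yl)-2-methoxybenzene | COc1ccccc1CCC(Br)=C
F8 | step 7 | [4-(2-methoxyphenyl)but-1-en-2-yl]lithium | COc1ccccc1CCC([Li])=C
F9 | step 7 | 4-hydroxy-4-[4-(2-methoxyphenyl)but-1-en-2-yl]-2-methyl-3-(propan-2-yloxy)cyclobut-2-en-1-one (racemic) | COc1ccccc1CCC(=C)C1(O)C(=O)C(C)=C1OC(C)C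
F10 | step 7 | 5-[2-(2-methoxyphenyl)ethyl]-2-methyl-3-(propan-2-yloxy)benzene-1,4-diol | COc1ccccc1CCc1cc(O)c(C)c(OC(C)C)c1O
F11 | step 7 | 5-[2-(2-methoxyphenyl)ethyl]-2-methyl-3-(propan-2-yloxy)cyclohexa-2,5-diene-1,4-dione | COc1ccccc1CCC1=CC(=O)C(C)=C(OC(C)C)C1=O
F12 | step 9 | 2,2'-bis[2-(2-methoxyphenyl)ethyl]-5,5'-dimethyl-[1,1'-biphenyl]-3,3',4,4',6,6'-hexol | COc1ccccc1CCc1c(O)c(O)c(C)c(O)c1-c1c(O)c(C)c(O)c(O)c1CCc1ccccc1OC
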